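Everything rests on one disconnection in unit A. There C8 holds the phenolic oxygen of ring B, the carbinol carbon C7 and C9 together, the pattern a carbene carbon acquires when it joins a phenol O–H to a formyl group. A rhodium-carbenoid three-component coupling therefore forms C8–O and C7–C8 and sets both stereocentres in one operation. Its precursors are three commercial compounds: ethyl diazoacetate (C8, C9), methyl syringate (ring B) and O-acetylvanillin (ring A, C7), whose acetyl group makes the aldehyde a better acceptor. The derived ring B aldehyde is then joined by auxiliary aldol chemistry to an aryloxyacetyl imide of the ring C/D dihydrobenzofuran; Heck vinylation and desilylation finish.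

Key step: step 1

Labels: ring A with C7–C9 is the guaiacyl unit, ring B with C7'–C9' the inner syringyl unit, ring C the syringyl ring on C7'', ring D the arene of the dihydrobenzofuran (C7'' = its C2, C8'' = its C3, C9'' = CH2OH). The descriptors at C8, C8' and C8'' change between the carbonyl stage (R) and the alcohol stage (S) only because the CIP ranking changes.
Assumption: the sense of induction of the phosphoric acid in step 1 cannot be fixed beforehand; the route is written for the enantiomer of the acid that gives the (2R,3R)-ester.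

Step 1
Reactants: 1 4-formyl-2-methoxyphenyl acetate (O-acetylvanillin); 2 ethyl diazoacetate; 3 methyl 4-hydroxy-3,5-dimethoxybenzoate (methyl syringate)
Product: 5 ethyl (2R,3R)-3-(4-acetoxy-3-methoxyphenyl)-2-(2,6-dimethoxy-4-methoxycarbonylphenoxy)-3-hydroxypropanoate (erythro), via oxonium ylide 4 (not isolated)
Conditions: Rh2(OAc)4 (2 mol%), TRIP [3,3'-bis(2,4,6-triisopropylphenyl)-1,1'-binaphthyl-2,2'-diyl hydrogen phosphate] (10 mol%, enantiomer chosen to give 5), 4 Å MS, CH2Cl2, −20 °C; 2 added over 6 h to 1 (2 equiv) and 3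
Reagents that add atoms: none
Why: Proposed new method: Rh2(OAc)4 decomposes 2 to an electrophilic rhodium carbenoid, the hindered phenol oxygen of 3 adds to it, and the protic oxonium ylide 4 (an enol equivalent of the aryloxyacetate) is captured at carbon by aldehyde 1, which the chiral phosphoric acid activates by hydrogen bonding, before the 1,2-proton shift to the plain O–H insertion product takes place, so that C8–O and C7–C8 form in one flask. The closest known reaction type is the rhodium/Brønsted acid co-catalysed three-component aldol-type trapping of alcohol-derived oxonium ylides of aryl diazoacetates by activated aldehydes; new here are the acceptor-only diazo ester, the phenolic O–H partner and the only moderately activated aldehyde. No ring is closed. C7 and C8 are both set under catalyst control: the phosphate bridges the enol O–H and the formyl oxygen in a cyclic transition state in which the aryloxy group and the aryl group of 1 lie apart (anti, erythro), and the 3,3'-aryl groups of the acid choose the enantiotopic faces. The selectivity needed is trapping over proton transfer and over carbene dimerisation; it is secured by the electron-withdrawing acetoxy group of 1 (a better acceptor than a silyl- or alkyl-protected vanillin), by slow addition of 2 to an excess of 1 at low temperature, and by the two ortho methoxy groups of 3, which can hold the oxonium proton in an internal hydrogen bond and so delay its shift.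

Step 2
Reactants: 5 erythro hydroxy ester
Product: 6 ethyl (2R,3R)-3-(4-acetoxy-3-methoxyphenyl)-3-(tert-butyldimethylsilyloxy)-2-(2,6-dimethoxy-4-methoxycarbonylphenoxy)propanoate
Conditions: TBSOTf, 2,6-lutidine, CH2Cl2, −78 to 0 °C
Reagents that add atoms: tert-butyldimethylsilyl triflate, CC(C)(C)[Si](C)(C)OS(=O)(=O)C(F)(F)F
Why: Silyl ether formation with a silyl triflate and a hindered base is routine for a secondary alcohol, leaves the esters alone, blocks retro-aldol cleavage during the reduction and keeps C7–OH away from the later benzylic oxidant.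

Step 3
Reactants: 6 silylated diester
Product: 7 4-[(1R,2S)-1-(tert-butyldimethylsilyloxy)-3-hydroxy-2-(4-hydroxymethyl-2,6-dimethoxyphenoxy)propyl]-2-methoxyphenol
Conditions: LiAlH4, THF, 0 °C; aqueous Rochelle salt work-up
Reagents that add atoms: none
Why: Hydride reduction of esters converts the ethyl ester to C9–OH and the benzoate to the ring B benzylic alcohol and cleaves the aryl acetate, while the silyl ether and both stereocentres, no longer next to a carbonyl group, are not touched.

Step 4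
Reactants: 7 phenol diol
Product: 8 4-{[(1R,2S)-1-(tert-butyldimethylsilyloxy)-3-hydroxy-1-(4-hydroxy-3-methoxyphenyl)propan-2-yl]oxy}-3,5-dimethoxybenzaldehyde
Conditions: MnO2 (activated, excess), CH2Cl2, rt
Reagents that add atoms: none
Why: Chemoselective benzylic oxidation by MnO2 should convert only the ring B hydroxymethyl group, because C9–OH is not benzylic and the only other benzylic oxygen (C7) is silylated.

Step 5
Reactants: 8 hydroxy aldehyde
Product: 9 4-{[(1R,2S)-1,3-bis(tert-butyldimethylsilyloxy)-1-[4-(tert-butyldimethylsilyloxy)-3-methoxyphenyl]propan-2-yl]oxy}-3,5-dimethoxybenzaldehyde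
Conditions: TBSCl (2.5 equiv), imidazole, DMF, rt
Reagents that add atoms: tert-butyldimethylsilyl chloride, CC(C)(C)[Si](C)(C)Cl
Why: Imidazole-mediated silyl ether formation caps the phenol and the primary alcohol so that no acidic O–H remains for the boron aldol reaction.

Step 6
Reactants: 10 2-hydroxy-3-methoxybenzaldehyde (o-vanillin)
Product: 11 2-hydroxy-5-iodo-3-methoxybenzaldehyde
Conditions: NIS, MeCN, 0 °C to rt
Reagents that add atoms: N-iodosuccinimide, O=C1CCC(=O)N1I
Why: Electrophilic aromatic iodination goes para to the free phenol, the only strongly activated open position, and places the handle for the final Heck reaction at the future C5 of ring D.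

Step 7
Reactants: 11 iodophenol aldehyde
Product: 12 5-iodo-3-methoxy-2-(methoxymethoxy)benzaldehyde
Conditions: MOMCl, i-Pr2NEt, CH2Cl2, 0 °C to rt
Reagents that add atoms: chloromethyl methyl ether, COCCl
Why: O-alkylation of the phenol (Williamson-type) gives a MOM acetal that is stable to the basic homologation and to the aldol reaction and is removed by acid later.

Step 8
Reactants: 12 MOM-protected aldehyde
Product: 14 2-[5-iodo-3-methoxy-2-(methoxymethoxy)phenyl]acetonitrile, via tosylvinyl formamide 13 (not isolated)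
Conditions: TosMIC, t-BuOK, DME, −35 °C; then MeOH, reflux
Reagents that add atoms: tosylmethyl isocyanide, Cc1ccc(cc1)S(=O)(=O)C[N+]#[C-]
Why: The van Leusen reductive cyanation adds the isocyanide anion to the aldehyde, and methanolysis of the ring-opened formamide 13 expels formate and sulfinate to leave the nitrile homologated by one carbon.

Step 9
Reactants: 14 arylacetonitrile
Product: 15 2-[5-iodo-3-methoxy-2-(methoxymethoxy)phenyl]acetic acid
Conditions: KOH, EtOH/H2O, reflux; then 1 M HCl to pH 4, 0 °C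
Reagents that add atoms: water, O; potassium hydroxide, [K+].[OH-]
Why: Basic nitrile hydrolysis gives the carboxylate without harm to the MOM ether or the aryl iodide, and cold, mild acidification frees the acid.

Step 10
Reactants: 15 arylacetic acid; 16 (R)-4-benzyl-1,3-oxazolidin-2-one
Product: 18 (R)-4-benzyl-3-{2-[5-iodo-3-methoxy-2-(methoxymethoxy)phenyl]acetyl}-1,3-oxazolidin-2-one, via mixed pivalic anhydride 17 (not isolated)
Conditions: PivCl, Et3N, THF, −20 °C; then LiCl, 16, −20 °C to rt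
Reagents that add atoms: none
Why: N-Acylation of the oxazolidinone through the mixed pivalic anhydride with LiCl activation is a standard, mildly basic way to attach the auxiliary.

Step 11
Reactants: 19 4-hydroxy-3,5-dimethoxybenzaldehyde (syringaldehyde)
Product: 20 3,5-dimethoxy-4-(methoxymethoxy)benzaldehyde
Conditions: MOMCl, i-Pr2NEt, CH2Cl2, 0 °C to rt
Reagents that add atoms: chloromethyl methyl ether, COCCl
Why: O-Alkylation of the phenol as its MOM acetal removes the acidic proton before the boron aldol reaction and allows both phenols to be freed together in step 14.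

Step 12
Reactants: 18 arylacetyl imide; 20 MOM-protected syringaldehyde
Product: 23 (R)-4-benzyl-3-[(2R,3R)-3-[3,5-dimethoxy-4-(methoxymethoxy)phenyl]-3-hydroxy-2-[5-iodo-3-methoxy-2-(methoxymethoxy)phenyl]propanoyl]-1,3-oxazolidin-2-one, via Z-boron enolate 21 (not isolated), via boron aldolate 22 (not isolated)
Conditions: Bu2BOTf, i-Pr2NEt, CH2Cl2, −78 to 0 °C; 20, −78 to 0 °C; then pH 7 buffer, MeOH, 30% H2O2, 0 °C
Reagents that add atoms: none
Why: In this Evans syn aldol the Z-boron enolate 21 reacts through a chair Zimmerman–Traxler transition state on the face away from the benzyl group of the (R)-auxiliary, which fixes C8'' (R here, S after reduction) and gives the 2,3-syn adduct whose C7'' configuration is overwritten in step 14.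

Step 13
Reactants: 23 syn aldol adduct
Product: 24 (1R,2S)-1-[3,5-dimethoxy-4-(methoxymethoxy)phenyl]-2-[5-iodo-3-methoxy-2-(methoxymethoxy)phenyl]propane-1,3-diol
Conditions: LiBH4, MeOH (1 equiv), THF, 0 °C
Reagents that add atoms: none
Why: Reductive cleavage of the imide with LiBH4 releases C9''–OH and the auxiliary under conditions too mild to epimerise the α-aryl centre.

Step 14
Reactants: 24 bis-MOM diol
Product: 26 4-[(2R,3S)-3-hydroxymethyl-5-iodo-7-methoxy-2,3-dihydro-1-benzofuran-2-yl]-2,6-dimethoxyphenol, via deprotected tetraol 25 (not isolated)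
Conditions: 2 M aq. HCl, THF, 45 °C
Reagents that add atoms: none
Why: Aqueous acid hydrolyses both MOM acetals and ionises the p-hydroxybenzylic alcohol of 25 to a quinone-methide-type cation, which the ring D phenol captures in a 5-exo closure trans to the C8'' hydroxymethyl group, so that C7'' becomes R under control by C8'' (acid-mediated phenylcoumaran cyclisation).

Step 15
Reactants: 16 (R)-4-benzyl-1,3-oxazolidin-2-one; 27 bromoacetyl bromide
Product: 29 (R)-4-benzyl-3-(2-bromoacetyl)-1,3-oxazolidin-2-one, via lithiated oxazolidinone 28 (not isolated)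
Conditions: n-BuLi, THF, −78 °C; then 27, −78 to 0 °C
Reagents that add atoms: none
Why: N-Acylation of the lithium amide 28 by the acid bromide is much faster at low temperature than alkylation at the CH2Br group.

Step 16
Reactants: 26 dihydrobenzofuran phenol; 29 bromoacetyl imide
Product: 30 (R)-4-benzyl-3-{[4-((2R,3S)-3-hydroxymethyl-5-iodo-7-methoxy-2,3-dihydro-1-benzofuran-2-yl)-2,6-dimethoxyphenoxy]acetyl}-1,3-oxazolidin-2-one
Conditions: K2CO3, acetone, rt to 45 °C
Reagents that add atoms: none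
Why: In this Williamson ether synthesis carbonate deprotonates only the phenol, whose oxygen displaces the activated α-bromide while the far less acidic primary alcohol stays untouched.

Step 17
Reactants: 30 hydroxy imide
Product: 31 (R)-4-benzyl-3-{[4-((2R,3S)-3-(tert-butyldimethylsilyloxymethyl)-5-iodo-7-methoxy-2,3-dihydro-1-benzofuran-2-yl)-2,6-dimethoxyphenoxy]acetyl}-1,3-oxazolidin-2-one
Conditions: TBSCl, imidazole, DMF, rt
Reagents that add atoms: tert-butyldimethylsilyl chloride, CC(C)(C)[Si](C)(C)Cl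
Why: Silyl ether formation at the primary alcohol removes the last free hydroxyl group before enolisation and before the Mitsunobu step.

Step 18
Reactants: 31 aryloxyacetyl imide; 9 ring B aldehyde
Product: 34 (7'S,8'R)-syn aldol adduct of 31 and 9 (imide with 7'-OH), via Z-boron enolate 32 (not isolated), via boron aldolate 33 (not isolated)
Conditions: Bu2BOTf, i-Pr2NEt, CH2Cl2, −78 to 0 °C; 9, −78 to 0 °C; then pH 7 buffer, MeOH, 30% H2O2, 0 °C
Reagents that add atoms: none
Why: In this Evans syn aldol of an aryloxyacetyl imide the Z-boron enolate 32 adds to 9 through a closed chair transition state on the face opposite the benzyl group, which sets C8' as the target requires and C7' as its syn (threo) epimer under auxiliary control.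

Step 19
Reactants: 34 syn aldol adduct
Product: 35 (7'R,8'R)-anti 7'-O-(4-nitrobenzoyl) imide
Conditions: 4-nitrobenzoic acid, PPh3, DIAD, THF, 0 °C to rt
Reagents that add atoms: 4-nitrobenzoic acid, O=C(O)c1ccc(cc1)[N+](=O)[O-]
Why: Mitsunobu inversion with an acidic carboxylic acid displaces the activated benzylic oxygen at C7' by SN2, turning the syn (threo) adduct into the anti (erythro) ester without touching C8'.

Step 20
Reactants: 35 inverted nitrobenzoate
Product: 36 (7R,8S,7'R,8'S,7''R,8''S)-7',9'-diol (5-iodo, four TBS ethers)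
Conditions: LiBH4 (excess), MeOH, THF, 0 °C to rt
Reagents that add atoms: none
Why: Reductive cleavage by LiBH4 converts the imide into C9'–OH and the activated nitrobenzoate into free C7'–OH in one operation and spares silyl ethers, the aryl iodide and all stereocentres.

Step 21
Reactants: 36 iodo diol; 37 acrolein
Product: 38 tetrakis-TBS ether of the target (E-enal)
Conditions: 37 (5 equiv), Pd(OAc)2 (10 mol%), n-Bu4NCl, NaHCO3, DMF, 50 °C
Reagents that add atoms: none
Why: In this Mizoroki–Heck reaction zerovalent palladium inserts into the aryl iodide, acrolein is carbopalladated at its terminal carbon and β-hydride elimination gives the E-enal under ligand-free phase-transfer conditions that tolerate free hydroxyl groups and silyl ethers.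

Step 22
Reactants: 38 silylated enal
Product: 39 CNP0192639.1 (target)
Conditions: HF·pyridine, pyridine, THF, 0 °C to rt
Reagents that add atoms: none
Why: Buffered fluoride desilylation should remove the three alkyl and the one aryl silyl ether without acid or base strong enough to epimerise the benzylic carbinols or attack the enal.

Compound list
1 | 4-formyl-2-methoxyphenyl acetate (O-acetylvanillin) | COc1cc(C=O)ccc1OC(C)=O | starting material
2 | ethyl diazoacetate | CCOC(=O)C=[N+]=[N-] | starting material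
3 | methyl 4-hydroxy-3,5-dimethoxybenzoate (methyl syringate) | COC(=O)c1cc(OC)c(O)c(OC)c1 | starting material
4 | protic oxonium ylide from the carbene of 2 and the phenol oxygen of 3 (not isolated) | CCOC(=O)[CH-][OH+]c1c(OC)cc(C(=O)OC)cc1OC | intermediate
5 | ethyl (2R,3R)-3-(4-acetoxy-3-methoxyphenyl)-2-(2,6-dimethoxy-4-methoxycarbonylphenoxy)-3-hydroxypropanoate (erythro) | COc1cc([C@@H](O)[C@H](C(=O)OCC)Oc2c(OC)cc(C(=O)OC)cc2OC)ccc1OC(C)=O | intermediate
6 | 3-O-TBS ether of 5, (2R,3R) | COc1cc([C@@H](O[Si](C)(C)C(C)(C)C)[C@H](C(=O)OCC)Oc2c(OC)cc(C(=O)OC)cc2OC)ccc1OC(C)=O | intermediate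
7 | 4-[(1R,2S)-1-(tert-butyldimethylsilyloxy)-3-hydroxy-2-(4-hydroxymethyl-2,6-dimethoxyphenoxy)propyl]-2-methoxyphenol | COc1cc([C@@H](O[Si](C)(C)C(C)(C)C)[C@H](CO)Oc2c(OC)cc(CO)cc2OC)ccc1O | intermediate
8 | 4-{[(1R,2S)-1-(tert-butyldimethylsilyloxy)-3-hydroxy-1-(4-hydroxy-3-methoxyphenyl)propan-2-yl]oxy}-3,5-dimethoxybenzaldehyde | COc1cc([C@@H](O[Si](C)(C)C(C)(C)C)[C@H](CO)Oc2c(OC)cc(C=O)cc2OC)ccc1O | intermediate
9 | 4-{[(1R,2S)-1,3-bis(tert-butyldimethylsilyloxy)-1-[4-(tert-butyldimethylsilyloxy)-3-methoxyphenyl]propan-2-yl]oxy}-3,5-dimethoxybenzaldehyde | COc1cc([C@@H](O[Si](C)(C)C(C)(C)C)[C@H](CO[Si](C)(C)C(C)(C)C)Oc2c(OC)cc(C=O)cc2OC)ccc1O[Si](C)(C)C(C)(C)C | intermediate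
10 | 2-hydroxy-3-methoxybenzaldehyde (o-vanillin) | COc1cccc(C=O)c1O | starting material
11 | 2-hydroxy-5-iodo-3-methoxybenzaldehyde | COc1cc(I)cc(C=O)c1O | intermediate
12 | 5-iodo-3-methoxy-2-(methoxymethoxy)benzaldehyde | COCOc1c(OC)cc(I)cc1C=O | intermediate
13 | N-{2-[5-iodo-3-methoxy-2-(methoxymethoxy)phenyl]-1-(4-methylbenzenesulfonyl)ethenyl}formamide, alkene geometry not defined (not isolated) | O=CNC(=Cc1cc(I)cc(OC)c1OCOC)S(=O)(=O)c1ccc(C)cc1 | intermediate
14 | 2-[5-iodo-3-methoxy-2-(methoxymethoxy)phenyl]acetonitrile | COCOc1c(OC)cc(I)cc1CC#N | intermediate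
15 | 2-[5-iodo-3-methoxy-2-(methoxymethoxy)phenyl]acetic acid | COCOc1c(OC)cc(I)cc1CC(=O)O | intermediate
16 | (R)-4-benzyl-1,3-oxazolidin-2-one | O=C1N[C@H](Cc2ccccc2)CO1 | starting material
17 | mixed anhydride of 15 with pivalic acid (not isolated) | COCOc1c(OC)cc(I)cc1CC(=O)OC(=O)C(C)(C)C | intermediate
18 | (R)-4-benzyl-3-{2-[5-iodo-3-methoxy-2-(methoxymethoxy)phenyl]acetyl}-1,3-oxazolidin-2-one | COCOc1c(OC)cc(I)cc1CC(=O)N2[C@H](Cc3ccccc3)COC2=O | intermediate
19 | 4-hydroxy-3,5-dimethoxybenzaldehyde (syringaldehyde) | COc1cc(C=O)cc(OC)c1O | starting material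
20 | 3,5-dimethoxy-4-(methoxymethoxy)benzaldehyde | COCOc1c(OC)cc(C=O)cc1OC | intermediate
21 | (Z)-dibutylboron enolate of 18 (not isolated) | CCCCB(CCCC)O/C(=C\c1cc(I)cc(OC)c1OCOC)N2[C@H](Cc3ccccc3)COC2=O | intermediate
22 | O-dibutylboryl aldolate of 23 (not isolated) | O=C(N1[C@H](Cc2ccccc2)COC1=O)[C@H](c3cc(I)cc(OC)c3OCOC)[C@@H](OB(CCCC)CCCC)c4cc(OC)c(OCOC)c(OC)c4 | intermediate
23 | (R)-4-benzyl-3-[(2R,3R)-3-[3,5-dimethoxy-4-(methoxymethoxy)phenyl]-3-hydroxy-2-[5-iodo-3-methoxy-2-(methoxymethoxy)phenyl]propanoyl]-1,3-oxazolidin-2-one (2,3-syn) | O=C(N1[C@H](Cc2ccccc2)COC1=O)[C@H](c3cc(I)cc(OC)c3OCOC)[C@@H](O)c4cc(OC)c(OCOC)c(OC)c4 | intermediate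
24 | (1R,2S)-1-[3,5-dimethoxy-4-(methoxymethoxy)phenyl]-2-[5-iodo-3-methoxy-2-(methoxymethoxy)phenyl]propane-1,3-diol | OC[C@H](c1cc(I)cc(OC)c1OCOC)[C@@H](O)c2cc(OC)c(OCOC)c(OC)c2 | intermediate
25 | (1R,2S)-1-(4-hydroxy-3,5-dimethoxyphenyl)-2-(2-hydroxy-5-iodo-3-methoxyphenyl)propane-1,3-diol (not isolated) | OC[C@H](c1cc(I)cc(OC)c1O)[C@@H](O)c2cc(OC)c(O)c(OC)c2 | intermediate
26 | 4-[(2R,3S)-3-hydroxymethyl-5-iodo-7-methoxy-2,3-dihydro-1-benzofuran-2-yl]-2,6-dimethoxyphenol (2,3-trans) | COc1cc([C@@H]2Oc3c(OC)cc(I)cc3[C@H]2CO)cc(OC)c1O | intermediate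
27 | bromoacetyl bromide | BrCC(Br)=O | starting material
28 | lithium salt of 16 (not isolated) | [Li+].O=C1[N-][C@H](Cc2ccccc2)CO1 | intermediate
29 | (R)-4-benzyl-3-(2-bromoacetyl)-1,3-oxazolidin-2-one | O=C(CBr)N1[C@H](Cc2ccccc2)COC1=O | intermediate
30 | (R)-4-benzyl-3-{[4-((2R,3S)-3-hydroxymethyl-5-iodo-7-methoxy-2,3-dihydro-1-benzofuran-2-yl)-2,6-dimethoxyphenoxy]acetyl}-1,3-oxazolidin-2-one | O=C(COc1c(OC)cc([C@@H]2Oc3c(OC)cc(I)cc3[C@H]2CO)cc1OC)N4[C@H](Cc5ccccc5)COC4=O | intermediate
31 | primary TBS ether of 30 | O=C(COc1c(OC)cc([C@@H]2Oc3c(OC)cc(I)cc3[C@H]2CO[Si](C)(C)C(C)(C)C)cc1OC)N4[C@H](Cc5ccccc5)COC4=O | intermediate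
32 | (Z)-dibutylboron enolate of 31 (not isolated) | CCCCB(CCCC)O/C(=C\Oc1c(OC)cc([C@@H]2Oc3c(OC)cc(I)cc3[C@H]2CO[Si](C)(C)C(C)(C)C)cc1OC)N4[C@H](Cc5ccccc5)COC4=O | intermediate
33 | O7'-dibutylboryl aldolate of 34 (not isolated) | COc1cc([C@@H](O[Si](C)(C)C(C)(C)C)[C@H](CO[Si](C)(C)C(C)(C)C)Oc2c(OC)cc([C@H](OB(CCCC)CCCC)[C@H](C(=O)N6[C@H](Cc7ccccc7)COC6=O)Oc3c(OC)cc([C@@H]4Oc5c(OC)cc(I)cc5[C@H]4CO[Si](C)(C)C(C)(C)C)cc3OC)cc2OC)ccc1O[Si](C)(C)C(C)(C)C | intermediate
34 | syn aldol adduct: (R)-4-benzyl-1,3-oxazolidin-2-one N-acylated by the unit B propanoyl chain, (7'S,8'R), with 7'-OH and ring B of 9 on C7' and the ring C aryloxy group of 31 on C8'; unit A (7R,8S) and the dihydrobenzofuran (7''R,8''S) as in 9 and 31 | COc1cc([C@@H](O[Si](C)(C)C(C)(C)C)[C@H](CO[Si](C)(C)C(C)(C)C)Oc2c(OC)cc([C@H](O)[C@H](C(=O)N6[C@H](Cc7ccccc7)COC6=O)Oc3c(OC)cc([C@@H]4Oc5c(OC)cc(I)cc5[C@H]4CO[Si](C)(C)C(C)(C)C)cc3OC)cc2OC)ccc1O[Si](C)(C)C(C)(C)C | intermediate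
35 | 7'-O-(4-nitrobenzoyl) imide with inverted C7', (7'R,8'R)-anti, otherwise as 34 | COc1cc([C@@H](O[Si](C)(C)C(C)(C)C)[C@H](CO[Si](C)(C)C(C)(C)C)Oc2c(OC)cc([C@@H](OC(=O)c8ccc(cc8)[N+](=O)[O-])[C@H](C(=O)N6[C@H](Cc7ccccc7)COC6=O)Oc3c(OC)cc([C@@H]4Oc5c(OC)cc(I)cc5[C@H]4CO[Si](C)(C)C(C)(C)C)cc3OC)cc2OC)ccc1O[Si](C)(C)C(C)(C)C | intermediate
36 | (7R,8S,7'R,8'S,7''R,8''S)-7',9'-diol: target skeleton with iodine at C5 of ring D in place of the propenal chain and TBS ethers on the ring A phenol, O7, O9 and O9'' | COc1cc([C@@H](O[Si](C)(C)C(C)(C)C)[C@H](CO[Si](C)(C)C(C)(C)C)Oc2c(OC)cc([C@@H](O)[C@H](CO)Oc3c(OC)cc([C@@H]4Oc5c(OC)cc(I)cc5[C@H]4CO[Si](C)(C)C(C)(C)C)cc3OC)cc2OC)ccc1O[Si](C)(C)C(C)(C)C | intermediate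
37 | acrolein (prop-2-enal) | C=CC=O | starting material
38 | target carrying TBS ethers on the ring A phenol, O7, O9 and O9'', (E)-enal, (7R,8S,7'R,8'S,7''R,8''S) | COc1cc([C@@H](O[Si](C)(C)C(C)(C)C)[C@H](CO[Si](C)(C)C(C)(C)C)Oc2c(OC)cc([C@@H](O)[C@H](CO)Oc3c(OC)cc([C@@H]4Oc5c(OC)cc(/C=C/C=O)cc5[C@H]4CO[Si](C)(C)C(C)(C)C)cc3OC)cc2OC)ccc1O[Si](C)(C)C(C)(C)C | intermediate
39 | CNP0192639.1, (7R,8S,7'R,8'S,7''R,8''S), (E)-enal | COc1cc([C@@H](O)[C@H](CO)Oc2c(OC)cc([C@@H](O)[C@H](CO)Oc3c(OC)cc([C@@H]4Oc5c(OC)cc(/C=C/C=O)cc5[C@H]4CO)cc3OC)cc2OC)ccc1O | target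

Total step count: 22.
Longest linear sequence: 15 steps (steps 6–10, 12–14, 16–22, from o-vanillin 10).

Steps most likely to fail

Step 1 (ylide capture). Proton transfer within the oxonium ylide may outrun the aldol-type capture, so that only O–H insertion occurs, or the acid may control the two new centres poorly. The fallback uses known auxiliary chemistry, sets out from 3 and comes back at 7. Compound 3 is O-alkylated (K2CO3, acetone) with (S)-4-benzyl-3-(2-bromoacetyl)-1,3-oxazolidin-2-one F1, which is made from commercial (S)-4-benzyl-1,3-oxazolidin-2-one and 27 as in step 15, to give the aryloxyacetyl imide F2. A MgCl2-catalysed direct anti-aldol addition to 1 (MgCl2, Et3N, TMSCl, EtOAc, rt) should then give the silylated anti adduct F3 by attack on the magnesium-chelated Z-enolate face away from the benzyl group, and citric acid in MeOH frees the alcohol F4. TBSOTf with 2,6-lutidine gives the silyl ether F5, and LiAlH4 as in step 3, which here also releases the auxiliary, returns the route at 7.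

Step 19 (Mitsunobu inversion). Elimination across C7'–C8' or ionisation of the hindered benzylic oxyphosphonium ion may compete, with loss of clean inversion. The fallback sets out from 26 and comes back at 36, and needs no inversion. Phenol 26 is alkylated with F1 (K2CO3, acetone) to the (S)-configured imide F6, which is silylated (TBSCl, imidazole) to F7. The MgCl2/Et3N/TMSCl anti-aldol addition of F7 to 9 should give the anti adduct directly as its trimethylsilyl ether F8, citric acid in MeOH gives the alcohol F9, and LiBH4 as in step 20 returns the route at 36.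

Step 21 (Heck reaction). Acrolein may polymerise and the catalyst may die before the electron-rich aryl iodide is consumed. The fallback sets out from 36 and comes back at 38. A Suzuki–Miyaura coupling of 36 with commercial (E)-2-(3,3-diethoxyprop-1-enyl)-4,4,5,5-tetramethyl-1,3,2-dioxaborolane (Pd(dppf)Cl2, NaHCO3, THF/H2O, 50 °C) should give the enal diethyl acetal F10, and PPTS in wet acetone at rt unmasks the aldehyde to give 38.

Further compounds
F1 | step 1 | (S)-4-benzyl-3-(2-bromoacetyl)-1,3-oxazolidin-2-one | O=C(CBr)N1[C@@H](Cc2ccccc2)COC1=O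
F2 | step 1 | (S)-4-benzyl-3-[(2,6-dimethoxy-4-methoxycarbonylphenoxy)acetyl]-1,3-oxazolidin-2-one | COC(=O)c1cc(OC)c(OCC(=O)N2[C@@H](Cc3ccccc3)COC2=O)c(OC)c1
F3 | step 1 | (S)-4-benzyl-3-[(2R,3R)-3-(4-acetoxy-3-methoxyphenyl)-2-(2,6-dimethoxy-4-methoxycarbonylphenoxy)-3-(trimethylsilyloxy)propanoyl]-1,3-oxazolidin-2-one | COc1cc([C@@H](O[Si](C)(C)C)[C@H](C(=O)N2[C@@H](Cc3ccccc3)COC2=O)Oc4c(OC)cc(C(=O)OC)cc4OC)ccc1OC(C)=O
F4 | step 1 | (S)-4-benzyl-3-[(2R,3R)-3-(4-acetoxy-3-methoxyphenyl)-2-(2,6-dimethoxy-4-methoxycarbonylphenoxy)-3-hydroxypropanoyl]-1,3-oxazolidin-2-one | COc1cc([C@@H](O)[C@H](C(=O)N2[C@@H](Cc3ccccc3)COC2=O)Oc4c(OC)cc(C(=O)OC)cc4OC)ccc1OC(C)=O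
F5 | step 1 | 3-O-TBS ether of F4 | COc1cc([C@@H](O[Si](C)(C)C(C)(C)C)[C@H](C(=O)N2[C@@H](Cc3ccccc3)COC2=O)Oc4c(OC)cc(C(=O)OC)cc4OC)ccc1OC(C)=O
F6 | step 19 | (S)-4-benzyl-3-{[4-((2R,3S)-3-hydroxymethyl-5-iodo-7-methoxy-2,3-dihydro-1-benzofuran-2-yl)-2,6-dimethoxyphenoxy]acetyl}-1,3-oxazolidin-2-one | O=C(COc1c(OC)cc([C@@H]2Oc3c(OC)cc(I)cc3[C@H]2CO)cc1OC)N4[C@@H](Cc5ccccc5)COC4=O
F7 | step 19 | primary TBS ether of F6 | O=C(COc1c(OC)cc([C@@H]2Oc3c(OC)cc(I)cc3[C@H]2CO[Si](C)(C)C(C)(C)C)cc1OC)N4[C@@H](Cc5ccccc5)COC4=O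
F8 | step 19 | (7'R,8'R)-anti aldol adduct of F7 and 9 as its 7'-O-trimethylsilyl ether, (S)-auxiliary | COc1cc([C@@H](O[Si](C)(C)C(C)(C)C)[C@H](CO[Si](C)(C)C(C)(C)C)Oc2c(OC)cc([C@@H](O[Si](C)(C)C)[C@H](C(=O)N6[C@@H](Cc7ccccc7)COC6=O)Oc3c(OC)cc([C@@H]4Oc5c(OC)cc(I)cc5[C@H]4CO[Si](C)(C)C(C)(C)C)cc3OC)cc2OC)ccc1O[Si](C)(C)C(C)(C)C
F9 | step 19 | (7'R,8'R)-anti aldol adduct of F7 and 9 with free 7'-OH, (S)-auxiliary | COc1cc([C@@H](O[Si](C)(C)C(C)(C)C)[C@H](CO[Si](C)(C)C(C)(C)C)Oc2c(OC)cc([C@@H](O)[C@H](C(=O)N6[C@@H](Cc7ccccc7)COC6=O)Oc3c(OC)cc([C@@H]4Oc5c(OC)cc(I)cc5[C@H]4CO[Si](C)(C)C(C)(C)C)cc3OC)cc2OC)ccc1O[Si](C)(C)C(C)(C)C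
F10 | step 21 | diethyl acetal of enal 38 | COc1cc([C@@H](O[Si](C)(C)C(C)(C)C)[C@H](CO[Si](C)(C)C(C)(C)C)Oc2c(OC)cc([C@@H](O)[C@H](CO)Oc3c(OC)cc([C@@H]4Oc5c(OC)cc(/C=C/C(OCC)OCC)cc5[C@H]4CO[Si](C)(C)C(C)(C)C)cc3OC)cc2OC)ccc1O[Si](C)(C)C(C)(C)C
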